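**Assumptions**
- The target SMILES is read as (5S,8R), with the 5-(5-phenylpentyl) and 8-OMe groups cis on the tetrahydro ring.
- Methyl 2-methoxy-3-oxobutanoate (4) is treated as a catalogue compound; if not, it is one step from methyl methoxyacetate (LDA, then AcCl).
- The antipode of the hydrogenation ligand that gives (5S,8R) must be fixed by a pilot run; the sense of induction is not predicted here.

**Retrosynthetic overview**
1. The N-OMe 4-pyridone comes from a 4-methoxypyridine N-oxide by an O-to-O methyl shift, so no N–O bond is built on a pyridone.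
2. Both stereocentres (C5 and C8, cis) come from one enantioselective, carbocycle-selective hydrogenation of a flat, fully aromatic 5,8-disubstituted quinoline. This replaces the usual plan of annulating a pyridone onto a pre-made chiral cyclohexanone and oxygenating C8 late.
3. The quinoline comes from a Conrad–Limpach reaction of 2-methoxy-5-(5-phenylpentyl)aniline with methyl 2-methoxyacetoacetate, then O-methylation.
4. The aniline comes from a B-alkyl Suzuki coupling of 5-bromo-2-methoxyaniline with 5-phenyl-1-pentene.
5. Ring order: benzene ring purchased, then the pyridone ring (Conrad–Limpach), then the benzo ring is de-aromatised last to give the cyclohexane.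

**Route**

Step 1
Reactants: 1 (5-phenyl-1-pentene), 2 (5-bromo-2-methoxyaniline)
Product: 3, 2-methoxy-5-(5-phenylpentyl)aniline
Conditions: 1, 9-BBN, THF, 0 °C to rt; then 2, Pd(dppf)Cl2 (5 mol%), aq K3PO4, THF/DMF, 65 °C
Reagents that add atoms: none (9-BBN contributes only H)
Why: Anti-Markovnikov hydroboration gives the primary B-alkyl-9-BBN, which undergoes B-alkyl Suzuki–Miyaura coupling with the aryl bromide; the free NH2 and OMe are tolerated.

Step 2
Reactants: 3 (2-methoxy-5-(5-phenylpentyl)aniline), 4 (methyl 2-methoxy-3-oxobutanoate)
Product: 5, methyl (E)-2-methoxy-3-{[2-methoxy-5-(5-phenylpentyl)phenyl]amino}but-2-enoate (NH syn to the ester, H-bonded)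
Conditions: TsOH·H2O (2 mol%), cyclohexane, reflux, Dean–Stark
Reagents that add atoms: none
Why: Acid-catalysed condensation of the aniline at the ketone (not the ester) at 80 °C or below gives the β-anilino enoate, the first stage of the Conrad–Limpach synthesis.

Step 3
Reactants: 5 (enamino ester)
Product: 6, 3,8-dimethoxy-2-methyl-5-(5-phenylpentyl)quinolin-4(1H)-one
Conditions: Ph2O, 250 °C, 20 min (slow addition), –MeOH
Reagents that add atoms: none
Why: Thermal Conrad–Limpach cyclisation (loss of MeOH, ring closure onto the arene) can only occur at the single free ortho position, which places the chain at C5 and OMe at C8.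

Step 4
Reactants: 6 (quinolone)
Product: 7, 3,4,8-trimethoxy-2-methyl-5-(5-phenylpentyl)quinoline
Conditions: MeI, Ag2CO3, CHCl3, 50 °C, dark
Reagents that add atoms: iodomethane, CI
Why: Silver-mediated alkylation of the ambident quinolone is O-selective, helped by the 2-Me and peri 8-OMe groups shielding N, and gives the 4-methoxyquinoline.

Step 5
Reactants: 7 (trimethoxyquinoline)
Product: 8, (5S,8R)-3,4,8-trimethoxy-2-methyl-5-(5-phenylpentyl)-5,6,7,8-tetrahydroquinoline (cis)
Conditions: Ru(η3-methallyl)2(cod) (5 mol%), PhTRAP (chiral trans-chelating bisferrocenyl diphosphine, 5.5 mol%, antipode per assumption), H2 (50 atm), EtOAc, 80 °C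
Reagents that add atoms: none (H2 only)
Why: Proposed new method: a chiral Ru hydride bound to the benzo ring should deliver all four hydrogens to C5–C8 from one face without arene dissociation, so the 5-alkyl and 8-OMe groups end up cis and the ligand selects the enantiotopic face to set C5 (S) and C8 (R) together; the fully substituted, electron-rich pyridine ring with N flanked by 2-Me and 8-OMe resists N-coordination and hydride addition, and the isolated phenyl is not reduced by molecular Ru–phosphine hydrides; the closest known reaction type is Ru/PhTRAP carbocycle-selective asymmetric hydrogenation of 8-substituted quinolines to 5,6,7,8-tetrahydroquinolines (also Ru–NHC carbocycle hydrogenation of quinoxalines), and ee would be upgraded by crystallisation of a tartrate salt of 8 if needed.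

Step 6
Reactants: 8 (tetrahydroquinoline)
Product: 9, (5S,8R)-3,4,8-trimethoxy-2-methyl-5-(5-phenylpentyl)-5,6,7,8-tetrahydroquinoline 1-oxide
Conditions: mCPBA (1.2 equiv), CH2Cl2, 0 °C to rt
Reagents that add atoms: mCPBA, O=C(OO)c1cccc(Cl)c1
Why: The electron-rich 2,6-dialkylpyridine nitrogen is the only site oxidised by the peracid (pyridine N-oxidation); the ethers, phenyl ring and both stereocentres are untouched.

Step 7
Reactants: 9 (N-oxide)
Product: 10, Waltherione H, (5S,8R)-1,3,8-trimethoxy-2-methyl-5-(5-phenylpentyl)-5,6,7,8-tetrahydroquinolin-4(1H)-one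
Conditions: MeI (10 equiv), MeCN, 80 °C, sealed tube, dark
Reagents that add atoms: iodomethane, CI (supplies the N–O–CH3; the 4-O–CH3 leaves as MeI, so the step is a net isomerisation)
Why: O-methylation of the N-oxide gives a 1,4-dimethoxypyridinium iodide, and iodide then removes the para-activated 4-O-methyl by SN2 to give the neutral 1-methoxy-4-pyridone; this is the 4-alkoxypyridine N-oxide to 1-alkoxy-4-pyridone rearrangement (N-oxide analogue of 4-methoxypyridine to N-methyl-4-pyridone), run without base so C8–H is not epimerised.

**Compound list**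
1 | 5-phenyl-1-pentene (pent-4-en-1-ylbenzene) | C=CCCCc1ccccc1 | starting material
2 | 5-bromo-2-methoxyaniline | COc1ccc(Br)cc1N | starting material
3 | 2-methoxy-5-(5-phenylpentyl)aniline | COc1ccc(CCCCCc2ccccc2)cc1N | intermediate
4 | methyl 2-methoxy-3-oxobutanoate | COC(=O)C(OC)C(C)=O | starting material
5 | methyl (E)-2-methoxy-3-{[2-methoxy-5-(5-phenylpentyl)phenyl]amino}but-2-enoate | COC(=O)/C(OC)=C(/C)Nc1cc(CCCCCc2ccccc2)ccc1OC | intermediate
6 | 3,8-dimethoxy-2-methyl-5-(5-phenylpentyl)quinolin-4(1H)-one | COc1c(C)[nH]c2c(OC)ccc(CCCCCc3ccccc3)c2c1=O | intermediate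
7 | 3,4,8-trimethoxy-2-methyl-5-(5-phenylpentyl)quinoline | COc1c(C)nc2c(OC)ccc(CCCCCc3ccccc3)c2c1OC | intermediate
8 | (5S,8R)-3,4,8-trimethoxy-2-methyl-5-(5-phenylpentyl)-5,6,7,8-tetrahydroquinoline | COc1c(C)nc2c(c1OC)[C@@H](CCCCCc1ccccc1)CC[C@H]2OC | intermediate
9 | (5S,8R)-3,4,8-trimethoxy-2-methyl-5-(5-phenylpentyl)-5,6,7,8-tetrahydroquinoline 1-oxide | COc1c(C)[n+]([O-])c2c(c1OC)[C@@H](CCCCCc1ccccc1)CC[C@H]2OC | intermediate
10 | Waltherione H, (5S,8R)-1,3,8-trimethoxy-2-methyl-5-(5-phenylpentyl)-5,6,7,8-tetrahydroquinolin-4(1H)-one | COc1c(C)n(OC)c2c(c1=O)[C@@H](CCCCCc1ccccc1)CC[C@H]2OC | target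

**Totals**
- Total steps: 7
- Longest linear sequence: 7

**Steps most likely to fail, with fallbacks**
1. Step 5 (asymmetric carbocycle hydrogenation). Risks are low ee on a tetrasubstituted benzo ring, loss of the C8–OMe by hydrogenolysis, and reduction of the phenyl or pyridine ring. Fallback: abandon arene reduction. Set C5 by Cu/phosphoramidite-catalysed conjugate addition of the 5-phenylpentyl zinc reagent to 2-cyclohexenone with enolate C-acylation, annulate the pyridine ring onto that 1,3-dicarbonyl, oxidise C8 to the ketone, then use catalyst-controlled transfer hydrogenation (Noyori) and O-methylation to set C8.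
2. Step 7 (methyl shift from 4-O to N–O). Risks are a stalled equilibrium or N–O cleavage. Fallback: separate the two events. Selectively demethylate the 4-OMe of N-oxide 9 with a soft nucleophile (PhSNa, DMF) to the 1-hydroxy-4-pyridone, then O-methylate the N–OH (MeI, K2CO3).
3. Step 3 (Conrad–Limpach closure next to the C5 chain). Risk is a low yield from peri strain at 250 °C. Fallback: change the order of events. Cyclise unhindered o-anisidine with 4 to 3,8-dimethoxy-2-methylquinolin-4-one, O-methylate, brominate at C5 (para to the 8-OMe, NBS), and attach the chain there by the B-alkyl Suzuki coupling of 1/9-BBN.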